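**Retrosynthetic overview**

1. Numbering (carotenoid): ring C1 = C(CH3)2, C2 = CH2, C3 = CH(OH), C4 = CH=, C5 = C(CH3)=, C6 = CH; the chain starts with C7=C8. The target, (3S,6R)-3-hydroxy-8'-apo-ε-caroten-8'-al (OH and chain cis), is cut at C7=C8 (Julia–Kocienski) into crocetin dialdehyde 15 and the C10 ring sulfone 14.
2. Sulfone 14 comes from bridged lactone 10 (a 2-oxabicyclo[2.2.2]oct-5-en-3-one). Its O–C(=O) bridge from the C3 oxygen to C7 is a ring that is not in the target: it is closed under epimerising conditions to force C6 into the cis relation to C3 and is cut again by LiAlH4. C3 is set beforehand by asymmetric transfer hydrogenation of keto acid 7.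
3. The carbocycle is made in one operation from two achiral esters: a Michael–Dieckmann [3+3] annulation of di-tert-butyl 3,3-dimethylglutarate 2 with methyl but-2-ynoate 3 forms the C5–C6 and the C2–C3 bond at the ketone oxidation level. The extra ester on C2 is a traceless activating group (lost as CO2).
4. Feature that makes this possible: the quaternary gem-dimethyl carbon C1 carries the ring carbons C2 and C6 as two homotopic CH2 arms (a hidden 3,3-dimethylglutarate, so it does not matter which arm adds and which is acylated). These arms face the three-carbon unit O–C3–C4=C5(CH3), a hidden but-2-ynoate. C1 also rules out enolisation, aromatisation and a four-ring closure.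
5. Ring order: six-membered carbocycle (step 2), then the temporary lactone ring (step 5), opened in step 6; the polyene is attached last (step 9).

Key step: step 2

Assumption: all-E crocetin dialdehyde 15 is taken as a purchasable specialty compound, and the sense of induction of the (S,S)-TsDPEN catalyst in step 4 is assigned from the aryl/alkenyl ketone model.

**Route**

Step 1
Reactants: 1 3,3-dimethylpentanedioic acid (3,3-dimethylglutaric acid)
Product: 2 di-tert-butyl 3,3-dimethylpentanedioate
Conditions: isobutylene (excess), H2SO4 (cat.), CH2Cl2, sealed vessel, 23 °C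
Reagents that add atoms: 2-methylprop-1-ene (isobutylene), CC(C)=C
Why: Acid-catalysed addition of the carboxylic acid groups to isobutylene (tert-butyl esterification through the tert-butyl cation) should give the diester, whose bulky ester groups suppress self-Claisen condensation and later leave under acid.

Step 2
Reactants: 2 di-tert-butyl 3,3-dimethylpentanedioate; 3 methyl but-2-ynoate
Product: 5 di-tert-butyl 2,2,4-trimethyl-6-oxocyclohex-4-ene-1,3-dicarboxylate (keto/enol and stereoisomer mixture), via Michael adduct triester 4 (not isolated)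
Conditions: LiN(i-Pr)2 (1.05 equiv), THF, −78 °C; 3 (1.0 equiv), −78 → −20 °C; KOt-Bu (1.2 equiv), −20 → 23 °C; AcOH
Reagents that add atoms: none
Why: The lithium enolate of 2 adds to the methyl-bearing β-carbon of ynoate 3 (Michael addition, C5–C6 bond), amine-mediated proton transfer gives the delocalised anion of triester 4, and after KOt-Bu has formed the enolate of the second arm a Dieckmann condensation on the methyl ester closes the ring (C2–C3 bond) with loss of methoxide. The closest known reaction type is the one-pot Michael–Dieckmann (Michael–Claisen) cyclocondensation of 1,3-diester carbon dinucleophiles such as 3-oxoglutarates with alkynoates, and of ester or ketone enolates with acrylates. The only ring closed is the six-membered carbocycle, by a 6-exo-trig acyl substitution that is helped by the gem-dimethyl (Thorpe–Ingold) effect. The two stereocentres that appear (the ester-bearing carbons C2 and C6) are deliberately left uncontrolled: C2 loses its ester in step 3 and C6 stays epimerisable until step 5 fixes it. The selectivities needed are chemo-, regio- and geometric: conjugate addition is favoured over carbonyl attack by running the first stage with the hindered tert-butyl ester lithium enolate at −78 °C, regiochemistry is no issue because the two arms of 2 are homotopic, and the E and Z forms of 4 interconvert through the pentadienyl-type anion so that both funnel into the one geometry that can cyclise. The reaction is pulled to completion by deprotonation of β-keto ester 5, and the quaternary carbon prevents both a self-Dieckmann closure of 2 and aromatisation of 5.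

Step 3
Reactants: 5 di-tert-butyl 2,2,4-trimethyl-6-oxocyclohex-4-ene-1,3-dicarboxylate
Product: 7 rac-2,6,6-trimethyl-4-oxocyclohex-2-ene-1-carboxylic acid, via keto diacid 6 (not isolated)
Conditions: CF3CO2H/CH2Cl2 (1:1), 23 °C; then toluene, 40 °C
Reagents that add atoms: none
Why: Acidolysis of both tert-butyl esters (loss of isobutylene) should give keto diacid 6, whose β-keto acid unit decarboxylates through the cyclic six-membered transition state at 40 °C, while the vinylogous acid on C6 has no such low-energy pathway and survives.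

Step 4
Reactants: 7 rac-2,6,6-trimethyl-4-oxocyclohex-2-ene-1-carboxylic acid
Product: 8 (4S)-4-hydroxy-2,6,6-trimethylcyclohex-2-ene-1-carboxylic acid (mixture of C1 epimers)
Conditions: RuCl[(S,S)-TsDPEN](p-cymene) (1 mol %), HCO2H/Et3N (5:2), 30 °C
Reagents that add atoms: none
Why: Noyori–Ikariya asymmetric transfer hydrogenation should reduce only the C=O group and set C3 as S by catalyst control (the conjugated C4=C5 π-bond takes the place of the aryl group of the aryl ketone model next to the η6-arene, as in the closely related reduction of the 4-carbonyl of 2,6,6-trimethylcyclohex-2-ene-1,4-dione), whereas the labile C6 centre is knowingly left as a mixture.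

Step 5
Reactants: 8 (4S)-4-hydroxy-2,6,6-trimethylcyclohex-2-ene-1-carboxylic acid (C1 epimers)
Product: 10 (1S,4R)-5,8,8-trimethyl-2-oxabicyclo[2.2.2]oct-5-en-3-one, via mixed trichlorobenzoic anhydride 9 (not isolated)
Conditions: 2,4,6-Cl3C6H2COCl, Et3N, THF, 23 °C; then DMAP, toluene (2 mM), 40 °C
Reagents that add atoms: none
Why: Yamaguchi lactonisation run as a dynamic process: the activated acyl group of this β,γ-unsaturated acid epimerises at C6 through its acylpyridinium dienolate or vinylketene under Et3N/DMAP while only the cis acyl species can be captured by the C3 hydroxyl, so both epimers should funnel into the one bridged lactone, in which C6 is set as R by the fixed C3 centre and is then locked at a bridgehead against epimerisation and double-bond migration (Bredt's rule).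

Step 6
Reactants: 10 (1S,4R)-5,8,8-trimethyl-2-oxabicyclo[2.2.2]oct-5-en-3-one
Product: 11 (1S,4R)-4-(hydroxymethyl)-3,5,5-trimethylcyclohex-2-en-1-ol
Conditions: LiAlH4, THF, 0 °C
Reagents that add atoms: none
Why: LiAlH4 reduction of the lactone cuts the temporary bridge to the cis-diol and touches neither stereocentre nor the trisubstituted alkene.

Step 7
Reactants: 11 (1S,4R)-4-(hydroxymethyl)-3,5,5-trimethylcyclohex-2-en-1-ol
Product: 12 (1S,4R)-3,5,5-trimethyl-4-{[(1-phenyl-1H-tetrazol-5-yl)sulfanyl]methyl}cyclohex-2-en-1-ol
Conditions: 1-phenyl-1H-tetrazole-5-thiol, PPh3, DIAD, THF, 0 °C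
Reagents that add atoms: 1-phenyl-1H-tetrazole-5-thiol, Sc1nnnn1-c1ccccc1
Why: Mitsunobu thioetherification should be selective for the primary alcohol because its alkoxyphosphonium ion forms and is displaced (SN2) by the acidic thiol much faster than that of the more hindered secondary allylic alcohol at 0 °C, and no stereocentre is involved.

Step 8
Reactants: 12 (1S,4R)-3,5,5-trimethyl-4-{[(1-phenyl-1H-tetrazol-5-yl)sulfanyl]methyl}cyclohex-2-en-1-ol
Product: 14 (1S,4R)-3,5,5-trimethyl-4-{[(1-phenyl-1H-tetrazol-5-yl)sulfonyl]methyl}cyclohex-2-en-1-ol, via sulfoxide 13 (not isolated)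
Conditions: (NH4)6Mo7O24·4H2O (10 mol %), 30% H2O2, EtOH, 0 → 23 °C
Reagents that add atoms: hydrogen peroxide, OO
Why: Molybdate-catalysed oxidation with H2O2 should convert the sulfide via sulfoxide 13 into the sulfone much faster than peroxomolybdate epoxidises the trisubstituted alkene.

Step 9
Reactants: 14 (1S,4R)-3,5,5-trimethyl-4-{[(1-phenyl-1H-tetrazol-5-yl)sulfonyl]methyl}cyclohex-2-en-1-ol; 15 crocetin dialdehyde
Product: 16 (3S,6R)-3-hydroxy-8'-apo-ε-caroten-8'-al (target)
Conditions: KN(SiMe3)2 (2.05 equiv), DME/THF, −78 °C; then 15 (3 equiv) in THF, −78 → −20 °C; aq NH4Cl; argon, dark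
Reagents that add atoms: none
Why: Julia–Kocienski olefination: the potassium α-sulfonyl carbanion adds to one formyl group of 15 (used in excess to favour mono-olefination) and Smiles rearrangement with anti-elimination of SO2 and the tetrazolone should give the (E)-C7=C8 bond, while no strong base is left to touch the C6–H of the polyenal that is formed.

**Compound list**

1 | 3,3-dimethylpentanedioic acid | OC(=O)CC(C)(C)CC(=O)O | starting material
2 | di-tert-butyl 3,3-dimethylpentanedioate | CC(C)(C)OC(=O)CC(C)(C)CC(=O)OC(C)(C)C | intermediate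
3 | methyl but-2-ynoate | CC#CC(=O)OC | starting material
4 | 7-tert-butyl 1-methyl 4-(tert-butoxycarbonyl)-3,5,5-trimethylhept-2-enedioate (E/Z mixture, not isolated) | COC(=O)C=C(C)C(C(=O)OC(C)(C)C)C(C)(C)CC(=O)OC(C)(C)C | intermediate
5 | di-tert-butyl 2,2,4-trimethyl-6-oxocyclohex-4-ene-1,3-dicarboxylate (stereoisomer mixture) | CC1=CC(=O)C(C(=O)OC(C)(C)C)C(C)(C)C1C(=O)OC(C)(C)C | intermediate
6 | 2,2,4-trimethyl-6-oxocyclohex-4-ene-1,3-dicarboxylic acid (not isolated) | CC1=CC(=O)C(C(=O)O)C(C)(C)C1C(=O)O | intermediate
7 | rac-2,6,6-trimethyl-4-oxocyclohex-2-ene-1-carboxylic acid | CC1=CC(=O)CC(C)(C)C1C(=O)O | intermediate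
8 | (4S)-4-hydroxy-2,6,6-trimethylcyclohex-2-ene-1-carboxylic acid (C1 epimers) | CC1=C[C@@H](O)CC(C)(C)C1C(=O)O | intermediate
9 | (4S)-4-hydroxy-2,6,6-trimethylcyclohex-2-ene-1-carboxylic 2,4,6-trichlorobenzoic anhydride (C1 epimers, not isolated) | CC1=C[C@@H](O)CC(C)(C)C1C(=O)OC(=O)c1c(Cl)cc(Cl)cc1Cl | intermediate
10 | (1S,4R)-5,8,8-trimethyl-2-oxabicyclo[2.2.2]oct-5-en-3-one | CC1=C[C@@H]2CC(C)(C)[C@H]1C(=O)O2 | intermediate
11 | (1S,4R)-4-(hydroxymethyl)-3,5,5-trimethylcyclohex-2-en-1-ol | CC1=C[C@@H](O)CC(C)(C)[C@H]1CO | intermediate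
12 | (1S,4R)-3,5,5-trimethyl-4-{[(1-phenyl-1H-tetrazol-5-yl)sulfanyl]methyl}cyclohex-2-en-1-ol | CC1=C[C@@H](O)CC(C)(C)[C@H]1CSc1nnnn1-c1ccccc1 | intermediate
13 | (1S,4R)-3,5,5-trimethyl-4-{[(1-phenyl-1H-tetrazol-5-yl)sulfinyl]methyl}cyclohex-2-en-1-ol (mixture at sulfur, not isolated) | CC1=C[C@@H](O)CC(C)(C)[C@H]1CS(=O)c1nnnn1-c1ccccc1 | intermediate
14 | (1S,4R)-3,5,5-trimethyl-4-{[(1-phenyl-1H-tetrazol-5-yl)sulfonyl]methyl}cyclohex-2-en-1-ol | CC1=C[C@@H](O)CC(C)(C)[C@H]1CS(=O)(=O)c1nnnn1-c1ccccc1 | intermediate
15 | crocetin dialdehyde, (2E,4E,6E,8E,10E,12E,14E)-2,6,11,15-tetramethylhexadeca-2,4,6,8,10,12,14-heptaenedial | O=C/C(C)=C/C=C/C(C)=C/C=C/C=C(C)/C=C/C=C(\C)C=O | starting material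
16 | (2E,4E,6E,8E,10E,12E,14E,16E)-17-[(1R,4S)-4-hydroxy-2,6,6-trimethylcyclohex-2-en-1-yl]-2,6,11,15-tetramethylheptadeca-2,4,6,8,10,12,14,16-octaenal | CC1=C[C@@H](O)CC(C)(C)[C@H]1/C=C/C(C)=C/C=C/C(C)=C/C=C/C=C(C)/C=C/C=C(\C)C=O | target

**Step count and risks**

Total steps: 9. Longest linear sequence: 9 steps (1 → 16); 3 and 15 are bought.

Steps most likely to fail:

1. Step 2 (annulation). The ester enolate may attack the ester carbonyl of 3 (1,2-addition) or deprotonate its propargylic methyl group instead of adding to the β-carbon, and the second ring closure may stall at the stage of the delocalised anion. Fallback, setting out from 2 and 3 and coming back at 5: 3 is hydroiodinated (NaI, AcOH, heat) to methyl (2Z)-3-iodobut-2-enoate F1. The lithium enolate of 2 (LiNCy2) is coupled with F1 under Pd(dba)2/P(t-Bu)3 catalysis (enolate α-alkenylation with retention of the alkene geometry), which makes the C5–C6 bond and gives 7-tert-butyl 1-methyl (2Z)-4-(tert-butoxycarbonyl)-3,5,5-trimethylhept-2-enedioate F2. F2 is isolated and closed in a separate Dieckmann condensation (KOt-Bu, THF) that makes the C2–C3 bond and gives 5.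

2. Step 5 (dynamic lactonisation). Intermolecular acylation (oligomer formation) or O-trichlorobenzoylation of the trans acyl species may outrun its epimerisation, and the bridged lactone may lose CO2 if it is overheated. Fallback, setting out from 8 and coming back at 10 (and at 7 for recycled material): the mixture is treated with a carbodiimide without amine base (EDC·HCl, CH2Cl2, 0 °C), under which only the cis acid (1R,4S)-4-hydroxy-2,6,6-trimethylcyclohex-2-ene-1-carboxylic acid F3 closes to 10. The trans acid (1S,4S)-4-hydroxy-2,6,6-trimethylcyclohex-2-ene-1-carboxylic acid F4 is recovered by bicarbonate extraction, oxidised with MnO2 (CH2Cl2) back to keto acid 7 and sent through step 4 again.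

3. Step 9 (olefination). Double olefination of the dialdehyde, erosion of E-selectivity with the conjugated aldehyde, and alkoxide-mediated enolisation of the polyenal product (loss of the C6 configuration) are the likely failure processes. Fallback, setting out from 14 and coming back at 16: 14 is silylated (TBSCl, imidazole, DMF) to tert-butyl(dimethyl){[(1S,4R)-3,5,5-trimethyl-4-{[(1-phenyl-1H-tetrazol-5-yl)sulfonyl]methyl}cyclohex-2-en-1-yl]oxy}silane F5. The olefination with 15 is then run with 1.05 equiv KN(SiMe3)2 so that no alkoxide is present, giving the silyl ether of the target, (2E,4E,6E,8E,10E,12E,14E,16E)-17-[(1R,4S)-4-{[tert-butyl(dimethyl)silyl]oxy}-2,6,6-trimethylcyclohex-2-en-1-yl]-2,6,11,15-tetramethylheptadeca-2,4,6,8,10,12,14,16-octaenal F6. The silyl group is removed with buffered HF·pyridine in THF to give 16; any 7Z isomer would be equilibrated to all-E by iodine-catalysed photoisomerisation.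

**Further compounds**

F1 | step 2 | methyl (2Z)-3-iodobut-2-enoate | COC(=O)/C=C(/C)I
F2 | step 2 | 7-tert-butyl 1-methyl (2Z)-4-(tert-butoxycarbonyl)-3,5,5-trimethylhept-2-enedioate | COC(=O)/C=C(/C)C(C(=O)OC(C)(C)C)C(C)(C)CC(=O)OC(C)(C)C
F3 | step 5 | (1R,4S)-4-hydroxy-2,6,6-trimethylcyclohex-2-ene-1-carboxylic acid | CC1=C[C@@H](O)CC(C)(C)[C@H]1C(=O)O
F4 | step 5 | (1S,4S)-4-hydroxy-2,6,6-trimethylcyclohex-2-ene-1-carboxylic acid | CC1=C[C@@H](O)CC(C)(C)[C@@H]1C(=O)O
F5 | step 9 | tert-butyl(dimethyl){[(1S,4R)-3,5,5-trimethyl-4-{[(1-phenyl-1H-tetrazol-5-yl)sulfonyl]methyl}cyclohex-2-en-1-yl]oxy}silane | CC1=C[C@@H](O[Si](C)(C)C(C)(C)C)CC(C)(C)[C@H]1CS(=O)(=O)c1nnnn1-c1ccccc1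
F6 | step 9 | (2E,4E,6E,8E,10E,12E,14E,16E)-17-[(1R,4S)-4-{[tert-butyl(dimethyl)silyl]oxy}-2,6,6-trimethylcyclohex-2-en-1-yl]-2,6,11,15-tetramethylheptadeca-2,4,6,8,10,12,14,16-octaenal | CC1=C[C@@H](O[Si](C)(C)C(C)(C)C)CC(C)(C)[C@H]1/C=C/C(C)=C/C=C/C(C)=C/C=C/C=C(C)/C=C/C=C(\C)C=O
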